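**Retrosynthetic overview**

1. The target is a cis‑fused hydrindenone: a cyclopentenone (C1 ketone, C2=C3 bearing CO2Me and C16H33, C3a, C7a) fused to a cyclohexene (C4–C7) whose hydrogens at C3a, C4, C7 and C7a are all cis.
2. Enabling feature: C4 and C7 each carry a carboxyl carbon and flank C5=C6 (retron of an (E,E)-diene with both carboxyls "outside"), C3a/C7a are the β/α carbons of the C1 ketone (retron of a cyclopentadienone 2π partner), and the all‑cis hydrogens are the signature of an endo adduct.
3. Cutting C4–C3a and C7–C7a gives a transient 2‑methoxycarbonyl‑3‑hexadecylcyclopentadienone, released in the flask from a stable β‑hydroxy ketone, and a tert‑butyl methyl (2E,4E)‑hexadecylmuconate; Cu(SbF6)2·tBu-box is to choose the face, and the tert‑butyl ester is cleaved last.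
4. Dienone precursor: furan → 2,5‑dialkylfuran → oxidative opening and intramolecular aldol. Diene: acetoacetate γ‑alkylation → (E)-enol triflate → Heck reaction.
5. Ring order: five‑membered ring first (step 6), six‑membered ring last (step 7).

Key step: step 7

Remark: atom numbers are those of the indene skeleton of the target; tBu-box is 2,2'-(propane-2,2-diyl)bis(4-tert-butyl-4,5-dihydro-1,3-oxazole); the sense of induction on this substrate class cannot be taken from precedent, so the ligand is used as whichever of its two equally available enantiomers delivers the drawn configuration.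

**Route**

Step 1
Reactants: 1 methyl acetoacetate; 2 1-bromopentadecane
Product: 4 methyl 3-oxononadecanoate, via acetoacetate dianion 3 (not isolated)
Conditions: NaH, THF, 0 °C; n-BuLi, 0 °C; then 2, 0 °C to rt; aq. HCl
Reagents that add atoms: none
Why: γ‑Alkylation of the acetoacetate dianion takes place at the more basic terminal carbon, so SN2 displacement of the primary bromide should give the β‑keto ester with the C16 chain on the ketone.

Step 2
Reactants: 4 methyl 3-oxononadecanoate
Product: 5 methyl (2E)-3-[(trifluoromethanesulfonyl)oxy]nonadec-2-enoate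
Conditions: Tf2O, aq. Me4NOH, toluene, 5 °C
Reagents that add atoms: trifluoromethanesulfonic anhydride, O=S(=O)(OS(=O)(=O)C(F)(F)F)C(F)(F)F
Why: Stereoselective enol triflation of the non‑chelated tetramethylammonium enolate, which prefers the extended geometry, should give the (E)-enol triflate (triflate trans to the ester; a chelating lithium counter‑ion would give Z), and this geometry later decides the configuration at C4.

Step 3
Reactants: 5 methyl (2E)-3-[(trifluoromethanesulfonyl)oxy]nonadec-2-enoate; 6 tert-butyl acrylate
Product: 7 1-tert-butyl 6-methyl (2E,4E)-4-hexadecylhexa-2,4-dienedioate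
Conditions: Pd(OAc)2 (5 mol %), PPh3, Et3N, DMF, 70 °C
Reagents that add atoms: none
Why: Heck reaction: oxidative addition of zerovalent palladium into the C–OTf bond with retention, syn insertion of the acrylate and syn β‑hydride elimination should give the (2E,4E)-diene with both carboxyl carbons on the outside of the s‑cis form.

Step 4
Reactants: 8 furan; 9 1-bromohexadecane
Product: 11 2-hexadecylfuran, via 2-furyllithium 10 (not isolated)
Conditions: n-BuLi, THF, 0 °C; then 9, 0 °C to rt
Reagents that add atoms: none
Why: α‑Lithiation of furan followed by SN2 alkylation of the aryllithium with a primary bromide is a standard route to 2‑alkylfurans.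

Step 5
Reactants: 11 2-hexadecylfuran; 12 methyl bromoacetate
Product: 15 methyl 2-(5-hexadecylfuran-2-yl)acetate, via 5-hexadecyl-2-furyllithium 13 (not isolated), via 5-hexadecyl-2-furylzinc chloride 14 (not isolated)
Conditions: n-BuLi, THF, 0 °C to rt; ZnCl2, 0 °C; then 12, Ni(acac)2 (5 mol %), PPh3, THF, rt
Reagents that add atoms: none
Why: Lithiation at the free α‑position, transmetalation to zinc and nickel‑catalysed Negishi‑type coupling of the arylzinc chloride with the bromoacetate should install the acetate side chain without attack on the ester.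

Step 6
Reactants: 15 methyl 2-(5-hexadecylfuran-2-yl)acetate
Product: 17 methyl 2-hexadecyl-2-hydroxy-5-oxocyclopent-3-ene-1-carboxylate (racemic mixture of both diastereomers), via cis-enedione 16 (not isolated)
Conditions: mCPBA, CH2Cl2, 0 °C; aq. NaHCO3 wash; then SiO2, CH2Cl2, rt
Reagents that add atoms: 3-chloroperoxybenzoic acid (mCPBA), OOC(=O)c1cccc(Cl)c1
Why: Peracid oxidation opens the 2,5‑dialkylfuran to the cis‑enedione, whose doubly activated methylene carbon adds to the long‑chain ketone in a 5‑exo intramolecular aldol addition that closes the five‑membered ring; the two new stereocentres are left uncontrolled because both are erased in step 7.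

Step 7
Reactants: 17 methyl 2-hexadecyl-2-hydroxy-5-oxocyclopent-3-ene-1-carboxylate; 7 1-tert-butyl 6-methyl (2E,4E)-4-hexadecylhexa-2,4-dienedioate
Product: 19 7-tert-butyl 2,4-dimethyl (3aR,4R,7R,7aS)-3,5-dihexadecyl-1-oxo-3a,4,7,7a-tetrahydro-1H-indene-2,4,7-tricarboxylate, via cyclopentadienone 18 (not isolated)
Conditions: Cu(SbF6)2·tBu-box (15 mol %, ligand enantiomer as required for 19), 4 Å MS, ClCH2CH2Cl, 40 °C; 17 added over 12 h to 7 (2 equiv)
Reagents that add atoms: none
Why: Proposed new method: divalent copper held by the C2‑symmetric bis(oxazoline) chelates the ring ketone and the ester carbonyl of 17, acidifies the hydrogen between them and drives loss of water to the copper‑bound cyclopentadienone 18 (both stereocentres of 17 are erased), and this strained, LUMO‑lowered 2π partner is taken up at its unsubstituted C3a=C7a bond by the s‑cis (2E,4E)-diene 7 in a concerted endo [4+2] cycloaddition. The closest known reaction types are the trapping of transient cyclopentadienones by added dienes and the bis(oxazoline)copper‑catalysed Diels–Alder reactions of chelating 2‑alkoxycarbonyl enones and quinones; what has not been shown is their union, with face control at the double bond remote from the ester of a fleeting dienone. The six‑membered ring (C3a, C4, C5, C6, C7, C7a) is closed by intermolecular suprafacial formation of C4–C3a and C7–C7a in one step. The E,E geometry puts both carboxyl carbons "outside" and so makes C4 and C7 cis to each other, the cis dienophile fixes C3a/C7a, the endo transition state (C1=O and C2=C3 under C5–C6) puts all four hydrogens on one face, and the absolute sense (addition to the Re face of C7a and the Si face of C3a) is set by the ligand tert‑butyl group that covers the other face beside the coordinated ketone. The step needs regioselectivity, secured by the largest diene HOMO coefficient at C4 (next to the C5 alkyl group, the two ester effects cancelling) meeting the largest LUMO coefficient at the enone β‑carbon C3a, and chemoselectivity for cross‑ over homo‑cycloaddition, secured by slow addition of 17 to excess 7 so that 18 never accumulates.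

Step 8
Reactants: 19 7-tert-butyl 2,4-dimethyl (3aR,4R,7R,7aS)-3,5-dihexadecyl-1-oxo-3a,4,7,7a-tetrahydro-1H-indene-2,4,7-tricarboxylate
Product: 20 (3aR,4R,7R,7aS)-3,5-dihexadecyl-2,4-bis(methoxycarbonyl)-1-oxo-3a,4,7,7a-tetrahydro-1H-indene-7-carboxylic acid
Conditions: TFA, CH2Cl2 (1:4), 0 °C
Reagents that add atoms: none
Why: Acidolysis of the tert‑butyl ester (E1 loss of 2‑methylpropene), kept cold and short so that the C5=C6 bond is not protonated, should free the C7 acid while the methyl esters, the enone and the four stereocentres stay untouched under non‑basic conditions.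

**Compound list**

1 | methyl acetoacetate | CC(=O)CC(=O)OC | starting material
2 | 1-bromopentadecane | CCCCCCCCCCCCCCCBr | starting material
3 | methyl acetoacetate dianion (lithium sodium salt) | [Li+].[Na+].C=C([O-])C=C([O-])OC | intermediate (not isolated)
4 | methyl 3-oxononadecanoate | CCCCCCCCCCCCCCCCC(=O)CC(=O)OC | intermediate
5 | methyl (2E)-3-[(trifluoromethanesulfonyl)oxy]nonadec-2-enoate | CCCCCCCCCCCCCCCC/C(OS(=O)(=O)C(F)(F)F)=C\C(=O)OC | intermediate
6 | tert-butyl acrylate | C=CC(=O)OC(C)(C)C | starting material
7 | 1-tert-butyl 6-methyl (2E,4E)-4-hexadecylhexa-2,4-dienedioate | CCCCCCCCCCCCCCCC/C(=C\C(=O)OC)/C=C/C(=O)OC(C)(C)C | intermediate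
8 | furan | c1ccoc1 | starting material
9 | 1-bromohexadecane | CCCCCCCCCCCCCCCCBr | starting material
10 | 2-furyllithium | [Li]c1ccco1 | intermediate (not isolated)
11 | 2-hexadecylfuran | CCCCCCCCCCCCCCCCc1ccco1 | intermediate
12 | methyl bromoacetate | COC(=O)CBr | starting material
13 | (5-hexadecylfuran-2-yl)lithium | [Li]c1ccc(CCCCCCCCCCCCCCCC)o1 | intermediate (not isolated)
14 | chloro(5-hexadecylfuran-2-yl)zinc | Cl[Zn]c1ccc(CCCCCCCCCCCCCCCC)o1 | intermediate (not isolated)
15 | methyl 2-(5-hexadecylfuran-2-yl)acetate | COC(=O)Cc1ccc(CCCCCCCCCCCCCCCC)o1 | intermediate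
16 | methyl (4Z)-3,6-dioxodocos-4-enoate | CCCCCCCCCCCCCCCCC(=O)/C=C\C(=O)CC(=O)OC | intermediate (not isolated)
17 | methyl 2-hexadecyl-2-hydroxy-5-oxocyclopent-3-ene-1-carboxylate (racemic, both diastereomers; no stereocentre defined) | CCCCCCCCCCCCCCCCC1(O)C=CC(=O)C1C(=O)OC | intermediate
18 | methyl 2-hexadecyl-5-oxocyclopenta-1,3-diene-1-carboxylate | CCCCCCCCCCCCCCCCC1=C(C(=O)OC)C(=O)C=C1 | intermediate (not isolated)
19 | 7-tert-butyl 2,4-dimethyl (3aR,4R,7R,7aS)-3,5-dihexadecyl-1-oxo-3a,4,7,7a-tetrahydro-1H-indene-2,4,7-tricarboxylate | CCCCCCCCCCCCCCCCC1=C[C@@H](C(=O)OC(C)(C)C)[C@H]2C(=O)C(C(=O)OC)=C(CCCCCCCCCCCCCCCC)[C@H]2[C@H]1C(=O)OC | intermediate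
20 | (3aR,4R,7R,7aS)-3,5-dihexadecyl-2,4-bis(methoxycarbonyl)-1-oxo-3a,4,7,7a-tetrahydro-1H-indene-7-carboxylic acid | CCCCCCCCCCCCCCCCC1=C[C@@H](C(=O)O)[C@H]2C(=O)C(C(=O)OC)=C(CCCCCCCCCCCCCCCC)[C@H]2[C@H]1C(=O)OC | target

**Step count and risks**

Total step count: 8. Longest linear sequence: 5 steps (steps 4, 5, 6, 7, 8; the diene branch, steps 1, 2, 3, 7, 8, is equally long).

Steps most likely to fail:

Step 7 (carries the label "Proposed new method:"). What may go wrong: the copper‑bound dienone is intercepted too slowly by the electron‑poor diene, so that homo‑cycloaddition of the dienone takes over; and the ligand, which sits on the far side of the ring, discriminates poorly between the two faces of C3a=C7a. The fallback uses known chemistry, sets out from 7 and 17 and comes back to the route at 20. Cleavage of the tert‑butyl ester of 7 (TFA, CH2Cl2) should give the diene acid (2E,4E)-4-hexadecyl-6-methoxy-6-oxohexa-2,4-dienoic acid F1. Steglich esterification (DCC, DMAP) with (S)-1-(4-methoxyphenyl)ethanol should convert it into the chiral diester 1-[(1S)-1-(4-methoxyphenyl)ethyl] 6-methyl (2E,4E)-4-hexadecylhexa-2,4-dienedioate F2. Slow addition of 17 to excess F2 in toluene at 90 °C, without metal, relies on thermal loss of water to 18 and the known uncatalysed endo trapping of a transient cyclopentadienone by a diene; any bridged isomer in which the dienone served as the 4π partner should converge on the fused adduct by Cope rearrangement on continued heating. Because the auxiliary is covalently bound, the two antipodal endo modes now give diastereomers, the wanted 7-[(1S)-1-(4-methoxyphenyl)ethyl] 2,4-dimethyl (3aR,4R,7R,7aS)-3,5-dihexadecyl-1-oxo-3a,4,7,7a-tetrahydro-1H-indene-2,4,7-tricarboxylate F3 and its (3aS,4S,7S,7aR) isomer F4, to be separated by chromatography. Acidolysis of F3 (TFA, anisole, CH2Cl2, 0 °C) should then give 20 directly.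

Step 5. What may go wrong: the furylzinc reagent is protonated by the acidic α‑hydrogens of the bromoacetate, and the bromoacetate is reduced or homo‑coupled at nickel instead of cross‑coupling. The fallback sets out from 11 and comes back at 15. Friedel–Crafts hydroxyalkylation of 11 at its free α‑position with methyl glyoxylate (Yb(OTf)3 cat., CH2Cl2) should give methyl 2-(5-hexadecylfuran-2-yl)-2-hydroxyacetate F5. Acetylation (Ac2O, pyridine) should give methyl 2-acetoxy-2-(5-hexadecylfuran-2-yl)acetate F6, and reductive cleavage of the α‑acetoxy group with SmI2 (THF–MeOH, −78 °C) should give 15.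

Step 6. What may go wrong: the peracid over‑oxidises the electron‑rich 2,5‑dialkylfuran or the β‑dicarbonyl side chain, and the cis‑enedione drifts to the trans isomer, which cannot cyclise. The fallback sets out from 11 and comes back at 17. The simpler monoalkylfuran 11 is opened with NBS in NaHCO3‑buffered aqueous acetone at −15 °C to the cis keto‑enal (2Z)-4-oxoicos-2-enal F7. Roskamp homologation of its aldehyde with methyl diazoacetate (SnCl2 cat., CH2Cl2, 0 °C) should generate 16 under neutral conditions, and 16 should close to 17 as in the main route.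

**Further compounds**

F1 | step 7 | (2E,4E)-4-hexadecyl-6-methoxy-6-oxohexa-2,4-dienoic acid | CCCCCCCCCCCCCCCC/C(=C\C(=O)OC)/C=C/C(=O)O
F2 | step 7 | 1-[(1S)-1-(4-methoxyphenyl)ethyl] 6-methyl (2E,4E)-4-hexadecylhexa-2,4-dienedioate | CCCCCCCCCCCCCCCC/C(=C\C(=O)OC)/C=C/C(=O)O[C@@H](C)c1ccc(OC)cc1
F3 | step 7 | 7-[(1S)-1-(4-methoxyphenyl)ethyl] 2,4-dimethyl (3aR,4R,7R,7aS)-3,5-dihexadecyl-1-oxo-3a,4,7,7a-tetrahydro-1H-indene-2,4,7-tricarboxylate | CCCCCCCCCCCCCCCCC1=C[C@@H](C(=O)O[C@@H](C)c3ccc(OC)cc3)[C@H]2C(=O)C(C(=O)OC)=C(CCCCCCCCCCCCCCCC)[C@H]2[C@H]1C(=O)OC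
F4 | step 7 | 7-[(1S)-1-(4-methoxyphenyl)ethyl] 2,4-dimethyl (3aS,4S,7S,7aR)-3,5-dihexadecyl-1-oxo-3a,4,7,7a-tetrahydro-1H-indene-2,4,7-tricarboxylate | CCCCCCCCCCCCCCCCC1=C[C@H](C(=O)O[C@@H](C)c3ccc(OC)cc3)[C@@H]2C(=O)C(C(=O)OC)=C(CCCCCCCCCCCCCCCC)[C@@H]2[C@@H]1C(=O)OC
F5 | step 5 | methyl 2-(5-hexadecylfuran-2-yl)-2-hydroxyacetate (racemic) | COC(=O)C(O)c1ccc(CCCCCCCCCCCCCCCC)o1
F6 | step 5 | methyl 2-acetoxy-2-(5-hexadecylfuran-2-yl)acetate (racemic) | COC(=O)C(OC(C)=O)c1ccc(CCCCCCCCCCCCCCCC)o1
F7 | step 6 | (2Z)-4-oxoicos-2-enal | CCCCCCCCCCCCCCCCC(=O)/C=C\C=O
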